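The route rests on cutting the C2–C3 bond of the pyranone ring (ring C). C2 is a methylene lying between O1 and the stereogenic C3, so it can be carried as the methyl group of an ortho-methoxy aryl ketone on ring A, while C3 is a diazo carbon that already bears the chromene (ring B). A chiral dirhodium carboxylate converts the diazo ketone into a carbene that inserts into a methoxy C–H bond; this one operation closes ring C, forms C2–C3 and sets C3. The precursor is a diaryl α-diazo ketone with the ring B ortho oxygen held as a triisopropylsilyl ether and the ring A para oxygen as a methoxymethyl ether.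

Key step: step 6

Numbering used: chroman-4-one positions O1, C2, C3, C4, C4a to C8a for rings C and A; primed positions for the aryl ring B at C3, whose 2'-oxygen is the C7 oxygen of the chromene.

Assumption: which enantiomer of the PTAD catalyst gives (S) at C3 cannot be derived reliably for this substrate; the sense of induction is to be established on a first run.

Assumption: 4-bromoresorcinol, 3-methylbut-2-enal and 1-(4-hydroxy-2-methoxyphenyl)ethanone are taken as purchasable.

Step 1
Reactants: 1 4-bromobenzene-1,3-diol (4-bromoresorcinol); 2 3-methylbut-2-enal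
Product: 3 6-bromo-2,2-dimethyl-2H-chromen-7-ol
Conditions: ethylenediammonium diacetate (10 mol %), toluene, 110 °C
Reagents that add atoms: none
Why: The amine salt should promote a Knoevenagel-type condensation of the enal at C6 of the resorcinol (ortho to one hydroxyl, para to the other, less hindered than C2) and the resulting dienone should close by oxa-6π electrocyclisation (formal [3+3] chromene annulation), while starting with the bromine in place means that the electron-rich styrene-like double bond never meets an electrophilic brominating agent.

Step 2
Reactants: 3 6-bromo-2,2-dimethyl-2H-chromen-7-ol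
Product: 4 [(6-bromo-2,2-dimethyl-2H-chromen-7-yl)oxy]tri(propan-2-yl)silane
Conditions: iPr3SiCl, imidazole, DMF, rt
Reagents that add atoms: triisopropylsilyl chloride, CC(C)[Si](Cl)(C(C)C)C(C)C
Why: Imidazole-promoted silylation of a phenol is routine even next to an ortho bromine, and the triisopropylsilyl ether masks the ring B ortho oxygen with a group that survives the basic steps ahead and offers no C–H bond at the 1,5-position of the later carbene.

Step 3
Reactants: 5 1-(4-hydroxy-2-methoxyphenyl)ethanone
Product: 6 1-[2-methoxy-4-(methoxymethoxy)phenyl]ethanone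
Conditions: MeOCH2Cl, iPr2NEt, CH2Cl2, 0 °C to rt
Reagents that add atoms: chloromethyl methyl ether, COCCl
Why: O-Alkylation of the acidic para-acyl phenol with chloromethyl methyl ether and a hindered amine (acetal protection) is routine, and the resulting formaldehyde acetal is inert to phosphate base, DBU, fluoride and, being para to the carbonyl, out of reach of the carbene.

Step 4
Reactants: 4 [(6-bromo-2,2-dimethyl-2H-chromen-7-yl)oxy]tri(propan-2-yl)silane; 6 1-[2-methoxy-4-(methoxymethoxy)phenyl]ethanone
Product: 7 2-[2,2-dimethyl-7-(triisopropylsilyloxy)-2H-chromen-6-yl]-1-[2-methoxy-4-(methoxymethoxy)phenyl]ethanone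
Conditions: Pd2(dba)3 (2 mol %), XPhos (2-dicyclohexylphosphino-2',4',6'-triisopropylbiphenyl, 5 mol %), K3PO4, toluene, 90 °C
Reagents that add atoms: none
Why: Palladium-catalysed α-arylation of a ketone (Buchwald–Hartwig type) should join the fragments through oxidative addition of zerovalent palladium into the C–Br bond of 4, exchange with the enolate of the methyl ketone and reductive elimination, the bulky ortho silyloxy group and biaryl phosphine stopping the reaction at monoarylation and the mild phosphate base sparing the aryl silyl ether.

Step 5
Reactants: 7 2-[2,2-dimethyl-7-(triisopropylsilyloxy)-2H-chromen-6-yl]-1-[2-methoxy-4-(methoxymethoxy)phenyl]ethanone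
Product: 8 2-diazo-2-[2,2-dimethyl-7-(triisopropylsilyloxy)-2H-chromen-6-yl]-1-[2-methoxy-4-(methoxymethoxy)phenyl]ethanone
Conditions: 4-acetamidobenzenesulfonyl azide, DBU, MeCN, 0 °C to rt, dark
Reagents that add atoms: 4-acetamidobenzenesulfonyl azide, CC(=O)Nc1ccc(cc1)S(=O)(=O)N=[N+]=[N-]
Why: Regitz diazo transfer should work directly because the methylene flanked by aryl and aroyl groups is acidic enough for DBU, its enolate adding to the terminal nitrogen of the sulfonyl azide and the adduct fragmenting to the α-aryl α-diazo ketone and the sulfonamide, as is standard for deoxybenzoins.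

Step 6
Reactants: 8 2-diazo-2-[2,2-dimethyl-7-(triisopropylsilyloxy)-2H-chromen-6-yl]-1-[2-methoxy-4-(methoxymethoxy)phenyl]ethanone
Product: 9 (3S)-3-[2,2-dimethyl-7-(triisopropylsilyloxy)-2H-chromen-6-yl]-7-(methoxymethoxy)chroman-4-one
Conditions: Rh2(PTAD)4 (dirhodium tetrakis[(1-adamantyl)(N-phthalimido)acetate], 1 mol %, the enantiomer that furnishes the 3S ketone), 4 Å molecular sieves, PhCF3, 0 °C, slow addition of 8 at high dilution
Reagents that add atoms: none
Why: Loss of dinitrogen at the dirhodium core should give a donor/acceptor carbene at C3, which takes a hydride-like hydrogen from the oxygen-activated methoxy C–H bond in a concerted three-centre transition state, so that C2–C3 and C3–H form together and no enol or enolate of the product is passed. The closest known reaction type is the dirhodium-carboxylate-catalysed intramolecular C–H insertion of ortho-alkoxyaryl α-diazo ketones to chroman-4-ones, read together with the primary C–H insertion of aryl methyl ethers by aryl-substituted carbenes. Ring C closes by 1,6-C–H insertion through the atoms C3, C4, C4a, C8a, O1 and the methyl carbon, the only ring size open on the ketone side because the ortho aromatic C–H would demand a four-membered ring. C3 is set under catalyst control, the chiral phthalimido-carboxylate ligands shaping the pocket in which the methoxy C–H bond meets one face of the carbene. The step needs site selectivity for the ring A methoxy group, and the substrate secures it: the ring B ortho oxygen carries silicon at the 1,5-position (no hydrogen there, and the isopropyl C–H bonds are hindered and α to silicon, hence not hydridic), the methoxymethyl group is para to the carbonyl, and the chromene double bond cannot be reached within the molecule. The competing attack of the methoxy oxygen on the carbene gives a five-membered oxonium ylide that should revert for want of a good migrating group under aprotic, sieve-dried conditions, while low temperature, a non-coordinating solvent and slow addition hold back that path, carbene dimerisation and Wolff rearrangement.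

Step 7
Reactants: 9 (3S)-3-[2,2-dimethyl-7-(triisopropylsilyloxy)-2H-chromen-6-yl]-7-(methoxymethoxy)chroman-4-one
Product: 10 (3S)-3-(7-hydroxy-2,2-dimethyl-2H-chromen-6-yl)-7-(methoxymethoxy)chroman-4-one
Conditions: HF·pyridine, pyridine, THF, 0 °C to rt
Reagents that add atoms: none
Why: Fluoride cleaves the aryl silyl ether by forming the strong Si–F bond (desilylation), and the pyridine-buffered, base-free medium should leave the formaldehyde acetal, the chromene and the enolisable C3–H alone and hold back acid-promoted closure of the freed phenol onto C4.

Step 8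
Reactants: 10 (3S)-3-(7-hydroxy-2,2-dimethyl-2H-chromen-6-yl)-7-(methoxymethoxy)chroman-4-one
Product: 11 (3S)-3-(7-methoxy-2,2-dimethyl-2H-chromen-6-yl)-7-(methoxymethoxy)chroman-4-one
Conditions: Me3SiCHN2 (2 M in hexanes), iPr2NEt (0.3 equiv), MeOH–MeCN 1:4, 0 °C to rt
Reagents that add atoms: trimethylsilyldiazomethane, C[Si](C)(C)C=[N+]=[N-]
Why: Methylation of a phenol with trimethylsilyldiazomethane in methanol (diazoalkane O-alkylation with loss of dinitrogen) runs close to neutrality, the small amount of hindered amine being buffered by the phenol, which is far more acidic than C3–H, so that the stereocentre should be kept while the protected 7-oxygen leaves the 2'-oxygen as the only site.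

Step 9
Reactants: 11 (3S)-3-(7-methoxy-2,2-dimethyl-2H-chromen-6-yl)-7-(methoxymethoxy)chroman-4-one
Product: 13 (3S)-7-hydroxy-3-(7-methoxy-2,2-dimethyl-2H-chromen-6-yl)chroman-4-one (target), via bromomethyl ether 12 (not isolated)
Conditions: Me2BBr, CH2Cl2, −78 °C; then aq. NaHCO3, THF, 0 °C
Reagents that add atoms: none
Why: Bromodimethylborane binds the methoxy oxygen of the formaldehyde acetal and delivers bromide to its methylene carbon at −78 °C (Lewis-acid acetal cleavage), and the bromomethyl ether is hydrolysed by the bicarbonate quench, an aprotic low-temperature sequence chosen over protic acid because acid-catalysed enolisation at C3 and protonation of the chromene should then not compete, the aryl methyl ether being inert at this temperature.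

Compound list

1 | 4-bromobenzene-1,3-diol (4-bromoresorcinol) | Oc1ccc(Br)c(O)c1 | starting material
2 | 3-methylbut-2-enal | CC(C)=CC=O | starting material
3 | 6-bromo-2,2-dimethyl-2H-chromen-7-ol | CC1(C)C=Cc2cc(Br)c(O)cc2O1 | intermediate
4 | [(6-bromo-2,2-dimethyl-2H-chromen-7-yl)oxy]tri(propan-2-yl)silane | CC(C)[Si](C(C)C)(C(C)C)Oc1cc2OC(C)(C)C=Cc2cc1Br | intermediate
5 | 1-(4-hydroxy-2-methoxyphenyl)ethanone | CC(=O)c1ccc(O)cc1OC | starting material
6 | 1-[2-methoxy-4-(methoxymethoxy)phenyl]ethanone | CC(=O)c1ccc(OCOC)cc1OC | intermediate
7 | 2-[2,2-dimethyl-7-(triisopropylsilyloxy)-2H-chromen-6-yl]-1-[2-methoxy-4-(methoxymethoxy)phenyl]ethanone | CC(C)[Si](C(C)C)(C(C)C)Oc1cc2OC(C)(C)C=Cc2cc1CC(=O)c1ccc(OCOC)cc1OC | intermediate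
8 | 2-diazo-2-[2,2-dimethyl-7-(triisopropylsilyloxy)-2H-chromen-6-yl]-1-[2-methoxy-4-(methoxymethoxy)phenyl]ethanone | CC(C)[Si](C(C)C)(C(C)C)Oc1cc2OC(C)(C)C=Cc2cc1C(=[N+]=[N-])C(=O)c1ccc(OCOC)cc1OC | intermediate
9 | (3S)-3-[2,2-dimethyl-7-(triisopropylsilyloxy)-2H-chromen-6-yl]-7-(methoxymethoxy)chroman-4-one | CC(C)[Si](C(C)C)(C(C)C)Oc1cc2OC(C)(C)C=Cc2cc1[C@H]1COc2cc(OCOC)ccc2C1=O | intermediate
10 | (3S)-3-(7-hydroxy-2,2-dimethyl-2H-chromen-6-yl)-7-(methoxymethoxy)chroman-4-one | Oc1cc2OC(C)(C)C=Cc2cc1[C@H]1COc2cc(OCOC)ccc2C1=O | intermediate
11 | (3S)-3-(7-methoxy-2,2-dimethyl-2H-chromen-6-yl)-7-(methoxymethoxy)chroman-4-one | COc1cc2OC(C)(C)C=Cc2cc1[C@H]1COc2cc(OCOC)ccc2C1=O | intermediate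
12 | (3S)-7-(bromomethoxy)-3-(7-methoxy-2,2-dimethyl-2H-chromen-6-yl)chroman-4-one (formed in the flask, not isolated) | COc1cc2OC(C)(C)C=Cc2cc1[C@H]1COc2cc(OCBr)ccc2C1=O | intermediate
13 | (3S)-7-hydroxy-3-(7-methoxy-2,2-dimethyl-2H-chromen-6-yl)chroman-4-one (CNP0226344.1) | COc1cc2c(cc1[C@H]1COc3cc(O)ccc3C1=O)C=CC(C)(C)O2 | target

Total step count: 9. Longest linear sequence: 8 steps (steps 1, 2, 4, 5, 6, 7, 8 and 9, from compound 1); step 3 is a one-step branch.

Steps most likely to fail

Step 6 (carbene insertion). The methoxy oxygen may capture the carbene faster than its C–H bond does, and the five-membered oxonium ylide may then drain away by methyl migration or demethylation. The twisted, doubly ortho-substituted donor aryl may also weaken enantioinduction, and the carbene may dimerise. The fallback uses known chemistry, sets out from 4 and returns at 9. Purchased 7-hydroxychroman-4-one is protected (MeOCH2Cl, iPr2NEt, CH2Cl2) as 7-(methoxymethoxy)chroman-4-one F1. Palladium-catalysed α-arylation of F1 with 4 (Pd2(dba)3, XPhos, K3PO4, toluene, 90 °C) should give the racemic 3-aryl chroman-4-one F2. F2 is resolved by preparative chromatography on a chiral stationary phase, the (R)-isomer being re-racemised with DBU and recycled. The (S)-isomer is 9, and the route continues with step 7.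

Step 4 (ketone α-arylation). The hindered ortho-silyloxy bromide may couple slowly, or the silyl group may be lost to base at 90 °C, after which the freed phenoxide would add to the ketone and dehydrate to a benzofuran. The fallback sets out from 6 and 4 and returns at 7. Compound 6 is converted (Me3SiOTf, Et3N, CH2Cl2, 0 °C) into its trimethylsilyl enol ether F3. F3 is arylated with 4 in the absence of any Brønsted base by the tin-fluoride-mediated palladium coupling of enol silanes (Pd(OAc)2, P(t-Bu)3, Bu3SnF, toluene, 85 °C), which should give 7.

Step 1 (chromene annulation). Condensation may take place at C2 between the two hydroxyls and lead to angular isomers, a second annulation may follow at the remaining free position, or the enal may oligomerise, so that little of the linear chromenol is recovered. The fallback sets out from 1 and returns at 3. Friedel–Crafts acylation of 1 with 3-methylbut-2-enoic acid in MeSO3H–P2O5 (70 °C), which acylates para to a hydroxyl and closes by oxa-Michael addition, should give 6-bromo-7-hydroxy-2,2-dimethylchroman-4-one F4. Reduction (NaBH4, MeOH, 0 °C) gives racemic 6-bromo-2,2-dimethylchromane-4,7-diol F5, and acid-catalysed dehydration (p-TsOH cat., toluene, 80 °C) gives 3.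

Further compounds

F1 | step 6 | 7-(methoxymethoxy)chroman-4-one | COCOc1ccc2C(=O)CCOc2c1
F2 | step 6 | racemic 3-[2,2-dimethyl-7-(triisopropylsilyloxy)-2H-chromen-6-yl]-7-(methoxymethoxy)chroman-4-one | CC(C)[Si](C(C)C)(C(C)C)Oc1cc2OC(C)(C)C=Cc2cc1C1COc2cc(OCOC)ccc2C1=O
F3 | step 4 | trimethyl({1-[2-methoxy-4-(methoxymethoxy)phenyl]ethenyl}oxy)silane | COCOc1ccc(C(=C)O[Si](C)(C)C)c(OC)c1
F4 | step 1 | 6-bromo-7-hydroxy-2,2-dimethylchroman-4-one | CC1(C)CC(=O)c2cc(Br)c(O)cc2O1
F5 | step 1 | racemic 6-bromo-2,2-dimethylchromane-4,7-diol | CC1(C)CC(O)c2cc(Br)c(O)cc2O1
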